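(The earlier runs and the new flask were generated by integration on assumed constants, and the scatter is random.)

The unit here is one substrate unit charged: a homo dimer holds two of them, and each unit ends in homo dimer or on the partner's side, so the question is how the units split.

| flask | substrate | partner | temperature | remark | time |
|---|---|---|---|---|---|
| Saturday's | 0.21 M | 0.378 M | 5 °C | run made earlier |  |
| Sunday's | 0.21 M | 0.53 M | 20 °C | run made earlier |  |
| Wednesday's | 0.21 M | 0.83 M | 5 °C | run made earlier |  |
| Friday's | 0.42 M | 0.378 M | 20 °C | run made earlier |  |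
| autumn | 0.21 M | 0.378 M | 20 °C | everything together at the start | 2.0 min |
| winter | 0.21 M | 0.378 M (fed, over 50 s) | 20 °C | all else is in the flask from the start; the feed brings no volume worth counting | 2.0 min |
| midnight | 0.21 M | 0.378 M (in portions, 2, over 50 s) | 20 °C | first portion at the start, last at 50 s | 2.0 min |
| dawn | 0.21 M (fed, over 50 s) | 0.378 M |  | the addition at −20 °C, then warmed to 20 °C; the feed brings no volume worth counting | 2.0 min |

| run | time / min | homo dimer / % | mono adduct / % | substrate / % |
|---|---|---|---|---|
| Saturday's | 0.333 | 25.5 | 8.6 | 63.6 |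
| Saturday's | 0.667 | 36.8 | 13.0 | 45.2 |
| Saturday's | 1.33 | 46.9 | 18.9 | 26.6 |
| Saturday's | 3.00 | 53.0 | 23.3 | 10.9 |
| Sunday's | 0.500 | 39.4 | 22.7 | 21.9 |
| Sunday's | 1.00 | 42.5 | 25.4 | 9.0 |
| Sunday's | 1.33 | 42.9 | 24.5 | 4.9 |
| Sunday's | 2.00 | 42.9 | 21.6 | 1.3 |
| Sunday's | 2.50 | 43.3 | 19.4 | 1.3 |
| Wednesday's | 0.417 | 24.8 | 19.1 | 48.6 |
| Wednesday's | 1.33 | 35.6 | 31.0 | 16.3 |
| Wednesday's | 2.00 | 36.5 | 32.0 | 8.9 |
| Wednesday's | 3.00 | 37.2 | 30.4 | 3.1 |
| Wednesday's | 5.00 | 36.8 | 23.3 | 0.7 |
| Friday's | 0.200 | 47.2 | 9.1 | 38.3 |
| Friday's | 0.667 | 62.3 | 14.6 | 13.4 |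
| Friday's | 1.00 | 64.8 | 15.4 | 7.9 |
| Friday's | 1.50 | 65.8 | 15.6 | 4.3 |
| Friday's | 2.50 | 66.3 | 14.5 | 1.4 |

(scatter of a reading: 0.3 percentage points)

- percent here means substrate units held: one homo dimer counts as two
- a reading or a percentage of mono adduct counts all its forms, free or not

- the flask that comes out highest in amount of homo dimer, in percent of the substrate charged; "all alike" if 1.5 percentage points covers them all (autumn / winter / midnight / dawn / all alike)
- amount of homo dimer at the end, in percent of the substrate charged, autumn
- amount of homo dimer at the end, in percent of the substrate charged, winter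
- amount of homo dimer at the end, in percent of the substrate charged, midnight
- amount of homo dimer at the end, in percent of the substrate charged, dawn

My reckoning climbs a ladder of times, fastest first.

1. Dimer time τ: the inverse of the second-order constant of substrate's loss to homo dimer, times c(substrate) charged. Friday's first reading, at 0.200 min, gives 0.325 min for 0.21 M.

2. In that reading 14.5% is neither homo dimer nor substrate. That is more than the 9.1% of mono adduct, and I count it all to the partner's side. Dividing the rates, homo dimer units per partner-side unit equal g·c(substrate)/c(partner), where g, the split number (a selectivity factor), reads 4.35.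

3. With partner steady and x = g·c(substrate charged)/c(partner), the homo dimer share, once the substrate is used up, is S = 1 − ln(1 + x)/x. It tends to the whole with no partner and to nothing with great excess.

4. Partner time at full charge: 2.42 τ, or 0.786 min. For autumn, taking partner as steady, I therefore reckon S = 49.2%.

5. The feed takes 50 s, longer than τ. By τ, 0.147 M of partner has been fed into winter; taking that as a steady c(partner), I reckon S = 68.2%. Reckoning midnight as if its first portion stood throughout gives x = 4.84 and S = 63.5%.

6. Saturday's first reading gives τ as 0.831 min at 5 °C. Carrying the factor between the two τ, taken per degree, down to −20 °C gives about 3.98 min, longer than the feed. I thus reckon dawn as a late batch with autumn's x.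

The forecast gave 50.5%, 67.5%, 63% and 50% for autumn, winter, midnight and dawn, with winter highest, holding that “starving the flask of partner early favours dimer”.

The flasks give 50.9%, 67.5%, 62.6% and 49.9%, and winter stands highest.

    substrate + partner → mono adduct + by-product (k = 0.0380 M⁻¹ s⁻¹, Ea = 44.0 kJ mol⁻¹)
    substrate + partner → other mono adduct + by-product (k = 0.0190 M⁻¹ s⁻¹, Ea = 67.0 kJ mol⁻¹)
    partner → decomposition product (k = 1.10 × 10⁻⁴ s⁻¹, Ea = 101 kJ mol⁻¹)
    2 substrate → homo dimer (k = 0.120 M⁻¹ s⁻¹, Ea = 42.0 kJ mol⁻¹)
    partner + other mono adduct → double product + by-product (k = 0.0150 M⁻¹ s⁻¹, Ea = 71.0 kJ mol⁻¹)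
    partner + mono adduct → double product + by-product (k = 0.0140 M⁻¹ s⁻¹, Ea = 51.0 kJ mol⁻¹)
    crystals ⇌ mono adduct, rate k7*(cs7 - [mono adduct]) while solid is left; crystals form when [mono adduct] > cs7 (solubility = 0.200 M, k = 0.260 s⁻¹)
    (constants at 20 °C)

Winter, with the partner fed over 50 s, ends 17 percentage points of homo dimer above autumn. The same x of 2.42 stands behind autumn and dawn, which end 1 point apart. Now take dawn's neighbour with 0.64 M of partner, 3.05 equiv. Its x is 1.43, so S = 37.9%. That flask gives 38.8%, with 4.8% of the charged substrate still there.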